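**Retrosynthetic overview**
1. Target 31 is cut at the C(sp2)–C(sp2) bond of the triene: a last-step Stille coupling joins vinyl iodide 20 (acyl chain plus epoxyquinol core) and dienylstannane amide 30 (aminocyclopentenone unit).
2. 20 comes from epoxy quinone monoketal 14. Direct alkenyl-metal addition to 14 would put the OH cis to the oxirane, so the carbinol is made by osmylation of an exocyclic enol ether on the face opposite the oxirane (16 to 18), then Takai iodo-olefination and ketal removal.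
3. 14 comes from anilide 12 by PhI(OAc)2 dearomatisation and cinchona phase-transfer epoxidation; 12 comes from acid 6 and 2,5-dimethoxyaniline 10 (from hydroquinone).
4. 6 comes from (S)-3-bromo-2-methylpropan-1-ol (Li2CuCl4 coupling, oxidation/Wittig); 30 comes from propargyl alcohol (hydrostannylation, Horner–Wadsworth–Emmons) and aminoenone salt 23 (from cyclopentane-1,3-dione).
5. Rings: both carbocycles are bought (the hydroquinone ring is dearomatised in step 8; the cyclopentanedione ring is carried through); the only ring formed is the oxirane (step 9).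

Assumption: the SMILES is read literally, i.e. the tertiary OH is trans to the oxirane oxygen and the trienyl chain cis to it, with (1S,5R,6R) ring and (4R) side-chain configuration.

**Acid fragment**

Step 1
Reactants: 1 (S)-3-bromo-2-methylpropan-1-ol; 2 propylmagnesium bromide
Product: 3 (R)-2-methylhexan-1-ol
Conditions: 2 (3 equiv), Li2CuCl4 (5 mol%), THF, −78 °C → rt; aq. work-up
Reagents that add atoms: none
Why: Kochi-type Li2CuCl4-catalysed sp3–sp3 cross-coupling of the primary bromide (the first equivalent of 2 only makes the magnesium alkoxide); the stereocentre is untouched and its descriptor changes from S to R only because the CH2Br arm becomes the butyl arm.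

Step 2
Reactants: 3 (R)-2-methylhexan-1-ol
Product: 5 ethyl (2E,4R)-2,4-dimethyloct-2-enoate, via (R)-2-methylhexanal 4 (not isolated)
Conditions: TEMPO (10 mol%), PhI(OAc)2 (1.1 equiv), CH2Cl2, rt; then Ph3P=C(Me)CO2Et (1.5 equiv), rt
Reagents that add atoms: ethyl 2-(triphenylphosphoranylidene)propanoate, CCOC(=O)C(C)=P(c1ccccc1)(c1ccccc1)c1ccccc1
Why: TEMPO/PhI(OAc)2 oxidation followed in the same pot by Wittig olefination with a stabilised ylide gives the (E)-trisubstituted enoate, and trapping the α-branched aldehyde at once avoids its epimerisation.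

Step 3
Reactants: 5 ethyl (2E,4R)-2,4-dimethyloct-2-enoate
Product: 6 (2E,4R)-2,4-dimethyloct-2-enoic acid
Conditions: LiOH, THF/MeOH/H2O, 40 °C; then 1 M HCl
Reagents that add atoms: lithium hydroxide, [Li+].[OH-]
Why: Ester saponification; the γ-stereocentre and the E-alkene are not affected by hydroxide at this temperature.

**Core fragment**

Step 4
Reactants: 7 hydroquinone
Product: 8 1,4-dimethoxybenzene
Conditions: MeI (2.5 equiv), K2CO3, acetone, reflux
Reagents that add atoms: iodomethane, CI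
Why: Double Williamson O-methylation of the phenoxide.

Step 5
Reactants: 8 1,4-dimethoxybenzene
Product: 9 1,4-dimethoxy-2-nitrobenzene
Conditions: 65% HNO3, AcOH, 0 °C → rt
Reagents that add atoms: nitric acid, O[N+](=O)[O-]
Why: Electrophilic aromatic nitration; all four free positions are equivalent and the nitro group deactivates the ring against a second nitration.

Step 6
Reactants: 9 1,4-dimethoxy-2-nitrobenzene
Product: 10 2,5-dimethoxyaniline
Conditions: H2 (1 atm), 10% Pd/C, EtOH, rt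
Reagents that add atoms: none
Why: Catalytic hydrogenation of the nitro group to the aniline.

Step 7
Reactants: 6 (2E,4R)-2,4-dimethyloct-2-enoic acid; 10 2,5-dimethoxyaniline
Product: 12 (2E,4R)-N-(2,5-dimethoxyphenyl)-2,4-dimethyloct-2-enamide, via acid chloride 11 (not isolated)
Conditions: (COCl)2, DMF (cat.), CH2Cl2, 0 °C → rt, evaporate; then 10, pyridine, CH2Cl2, 0 °C → rt
Reagents that add atoms: oxalyl chloride, ClC(=O)C(Cl)=O (chlorine of 11 only; nothing of it stays in 12)
Why: Acid chloride formation and N-acylation (Schotten–Baumann type) of the aniline; no stereocentre is involved.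

Step 8
Reactants: 12 (2E,4R)-N-(2,5-dimethoxyphenyl)-2,4-dimethyloct-2-enamide
Product: 13 (2E,4R)-N-(6,6-dimethoxy-3-oxocyclohexa-1,4-dien-1-yl)-2,4-dimethyloct-2-enamide
Conditions: PhI(OAc)2 (1.5 equiv), MeOH (trace H2O), 0 °C → rt
Reagents that add atoms: methanol, CO; water, O
Why: Hypervalent-iodine oxidative dearomatisation: methanol adds at the methoxy-bearing carbon ortho to nitrogen and the other methyl ether is hydrolysed, giving regioselectively the quinone monoketal whose free carbonyl is the vinylogous-amide one (the future carbinol carbon).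

Step 9
Reactants: 13 (2E,4R)-N-(6,6-dimethoxy-3-oxocyclohexa-1,4-dien-1-yl)-2,4-dimethyloct-2-enamide
Product: 14 (2E,4R)-N-[(1S,6R)-2,2-dimethoxy-5-oxo-7-oxabicyclo[4.1.0]hept-3-en-3-yl]-2,4-dimethyloct-2-enamide
Conditions: 70% aq. t-BuOOH, aq. NaOH, N-benzylcinchoninium chloride (20 mol%), toluene, rt; recrystallise
Reagents that add atoms: tert-butyl hydroperoxide, CC(C)(C)OO
Why: Wynberg-type phase-transfer Weitz–Scheffer epoxidation: the peroxide anion attacks only the electron-poor CH=CH of the enone (the other alkene is a vinylogous amide), the cinchoninium ion pair is chosen to select the face giving the (1S,6R) oxirane (the cinchonidinium salt gives the other epoxide), and the minor epoxide diastereomer is removed by recrystallisation.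

Step 10
Reactants: 14 (2E,4R)-N-[(1S,6R)-2,2-dimethoxy-5-oxo-7-oxabicyclo[4.1.0]hept-3-en-3-yl]-2,4-dimethyloct-2-enamide
Product: 16 (2E,4R)-N-[(1S,6S)-2,2-dimethoxy-5-(methoxymethylidene)-7-oxabicyclo[4.1.0]hept-3-en-3-yl]-2,4-dimethyloct-2-enamide (E/Z mixture at the enol ether), via beta-silyl carbinol 15 (not isolated)
Conditions: Me3SiCH2OMe, s-BuLi (3 equiv each), THF, −78 → −25 °C; add 14, −78 °C; then t-BuOK, −78 °C → rt
Reagents that add atoms: (methoxymethyl)trimethylsilane, COC[Si](C)(C)C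
Why: Peterson olefination with the α-methoxy-α-silyl carbanion (Magnus reagent): after N–H deprotonation by the first equivalent, 1,2-addition to the enone carbonyl and potassium-alkoxide-triggered loss of silanolate give the exocyclic enol ether, whose geometry is irrelevant because the carbon is re-oxidised in the next step.

Step 11
Reactants: 16 (2E,4R)-N-[(1S,6S)-2,2-dimethoxy-5-(methoxymethylidene)-7-oxabicyclo[4.1.0]hept-3-en-3-yl]-2,4-dimethyloct-2-enamide
Product: 18 (2E,4R)-N-[(1S,5R,6R)-5-formyl-5-hydroxy-2,2-dimethoxy-7-oxabicyclo[4.1.0]hept-3-en-3-yl]-2,4-dimethyloct-2-enamide, via methyl hemiacetal 17 (not isolated)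
Conditions: OsO4 (2 mol%), NMO (1.2 equiv), acetone/H2O (8:1), 0 °C; used crude
Reagents that add atoms: N-methylmorpholine N-oxide, C[N+]1([O-])CCOCC1; water, O (both oxygens are relayed through OsO4)
Why: Upjohn dihydroxylation of the most electron-rich alkene: OsO4 approaches the exocyclic enol ether from the face opposite the oxirane oxygen (steric shielding plus the usual anti-to-allylic-oxygen preference), so the new tertiary OH is trans to the oxirane and the carbon branch cis, and the hemiacetal collapses to the aldehyde with loss of methanol.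

Step 12
Reactants: 18 (2E,4R)-N-[(1S,5R,6R)-5-formyl-5-hydroxy-2,2-dimethoxy-7-oxabicyclo[4.1.0]hept-3-en-3-yl]-2,4-dimethyloct-2-enamide
Product: 19 (2E,4R)-N-[(1S,5S,6R)-5-hydroxy-5-[(E)-2-iodoethenyl]-2,2-dimethoxy-7-oxabicyclo[4.1.0]hept-3-en-3-yl]-2,4-dimethyloct-2-enamide
Conditions: CrCl2 (8 equiv), CHI3 (3 equiv), THF, 0 °C → rt, dark
Reagents that add atoms: iodoform, IC(I)I
Why: Takai iodo-olefination: the geminal dichromium species from CHI3/CrCl2 turns the non-enolisable α-hydroxy aldehyde into the (E)-vinyl iodide without base, so oxirane, ketal and the trans-epoxy alcohol (prone to Payne rearrangement under base) are left alone; the descriptor at the carbinol carbon changes only through substituent priorities.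

Step 13
Reactants: 19 (2E,4R)-N-[(1S,5S,6R)-5-hydroxy-5-[(E)-2-iodoethenyl]-2,2-dimethoxy-7-oxabicyclo[4.1.0]hept-3-en-3-yl]-2,4-dimethyloct-2-enamide
Product: 20 (2E,4R)-N-[(1S,5S,6R)-5-hydroxy-5-[(E)-2-iodoethenyl]-2-oxo-7-oxabicyclo[4.1.0]hept-3-en-3-yl]-2,4-dimethyloct-2-enamide
Conditions: Montmorillonite K10, CH2Cl2, rt
Reagents that add atoms: water, O
Why: Mild clay-mediated acid hydrolysis of the dimethyl ketal with adsorbed water, driven by formation of the amido-enone and gentle enough for the oxirane, the tertiary allylic alcohol and the vinyl iodide.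

**Stannane fragment**

Step 14
Reactants: 21 cyclopentane-1,3-dione
Product: 22 2-(hydroxyimino)cyclopentane-1,3-dione
Conditions: NaNO2, aq. HCl, 0 °C
Reagents that add atoms: sodium nitrite, [Na+].[O-]N=O
Why: Nitrosation of the enolised 1,3-dione at its central carbon and tautomerisation to the oxime.

Step 15
Reactants: 22 2-(hydroxyimino)cyclopentane-1,3-dione
Product: 23 2-amino-3-hydroxycyclopent-2-en-1-one hydrochloride
Conditions: H2 (1 atm), 10% Pd/C, HCl, EtOH, rt
Reagents that add atoms: hydrogen chloride, Cl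
Why: Hydrogenolysis of the oxime to the primary amine, trapped as the hydrochloride so that the α-amino dione cannot self-condense.

Step 16
Reactants: 24 prop-2-yn-1-ol
Product: 25 (E)-3-(tributylstannyl)prop-2-en-1-ol
Conditions: Bu3SnH (1.3 equiv), AIBN (cat.), 80 °C, neat; chromatography
Reagents that add atoms: tributyltin hydride, CCCC[SnH](CCCC)CCCC
Why: Radical hydrostannylation of the terminal alkyne; reversible stannyl-radical addition equilibrates the adducts to the thermodynamically favoured (E)-β-stannyl isomer, separated from minor isomers.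

Step 17
Reactants: 25 (E)-3-(tributylstannyl)prop-2-en-1-ol
Product: 26 (E)-3-(tributylstannyl)prop-2-enal
Conditions: MnO2 (15 equiv), CH2Cl2, rt
Reagents that add atoms: none
Why: Chemoselective MnO2 oxidation of the allylic alcohol with retention of alkene geometry and of the C–Sn bond.

Step 18
Reactants: 26 (E)-3-(tributylstannyl)prop-2-enal
Product: 27 ethyl (2E,4E)-5-(tributylstannyl)penta-2,4-dienoate
Conditions: (EtO)2P(O)CH2CO2Et, NaH, THF, 0 °C → rt
Reagents that add atoms: triethyl phosphonoacetate, CCOC(=O)CP(=O)(OCC)OCC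
Why: Horner–Wadsworth–Emmons olefination, which gives the new (E)-enoate double bond under thermodynamic control.

Step 19
Reactants: 27 ethyl (2E,4E)-5-(tributylstannyl)penta-2,4-dienoate
Product: 28 (2E,4E)-5-(tributylstannyl)penta-2,4-dienoic acid
Conditions: LiOH, THF/MeOH/H2O, rt; AcOH to pH 5
Reagents that add atoms: lithium hydroxide, [Li+].[OH-]
Why: Ester saponification with a weakly acidic work-up so that the vinylstannane is not protodestannylated.

Step 20
Reactants: 28 (2E,4E)-5-(tributylstannyl)penta-2,4-dienoic acid; 23 2-amino-3-hydroxycyclopent-2-en-1-one hydrochloride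
Product: 30 (2E,4E)-N-(2-hydroxy-5-oxocyclopent-1-en-1-yl)-5-(tributylstannyl)penta-2,4-dienamide, via mixed pivalic anhydride 29 (not isolated)
Conditions: t-BuCOCl, Et3N, THF, −20 °C; then 23, Et3N, DMF, −20 °C → rt
Reagents that add atoms: pivaloyl chloride, CC(C)(C)C(Cl)=O (pivaloyl part of 29 only; nothing of it stays in 30)
Why: Mixed-anhydride amide coupling: the amine attacks the less hindered dienoyl carbonyl, any enol ester rearranges to the more stable amide by O-to-N acyl shift, and the acid-free conditions keep the C–Sn bond.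

**Fragment union**

Step 21
Reactants: 20 (2E,4R)-N-[(1S,5S,6R)-5-hydroxy-5-[(E)-2-iodoethenyl]-2-oxo-7-oxabicyclo[4.1.0]hept-3-en-3-yl]-2,4-dimethyloct-2-enamide; 30 (2E,4E)-N-(2-hydroxy-5-oxocyclopent-1-en-1-yl)-5-(tributylstannyl)penta-2,4-dienamide
Product: 31 (2E,4R)-N-[(1S,5R,6R)-5-hydroxy-5-[(1E,3E,5E)-7-[(2-hydroxy-5-oxocyclopent-1-en-1-yl)amino]-7-oxohepta-1,3,5-trien-1-yl]-2-oxo-7-oxabicyclo[4.1.0]hept-3-en-3-yl]-2,4-dimethyloct-2-enamide
Conditions: PdCl2(MeCN)2 (5 mol%), DMF, rt, dark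
Reagents that add atoms: none
Why: Ligand-free Stille cross-coupling of vinyl iodide and dienylstannane at room temperature with retention of both alkene geometries gives the (E,E,E)-triene; no base is present, so the trans-epoxy alcohol and the enolised dione survive, and all stereocentres are carried over unchanged.

**Compound list**
1 | (S)-3-bromo-2-methylpropan-1-ol | BrC[C@@H](C)CO | starting material
2 | propylmagnesium bromide | CCC[Mg]Br | starting material
3 | (R)-2-methylhexan-1-ol | CCCC[C@@H](C)CO | intermediate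
4 | (R)-2-methylhexanal | CCCC[C@@H](C)C=O | intermediate
5 | ethyl (2E,4R)-2,4-dimethyloct-2-enoate | CCCC[C@@H](C)/C=C(\C)C(=O)OCC | intermediate
6 | (2E,4R)-2,4-dimethyloct-2-enoic acid | CCCC[C@@H](C)/C=C(\C)C(=O)O | intermediate
7 | hydroquinone | Oc1ccc(O)cc1 | starting material
8 | 1,4-dimethoxybenzene | COc1ccc(OC)cc1 | intermediate
9 | 1,4-dimethoxy-2-nitrobenzene | COc1ccc(OC)c(c1)[N+](=O)[O-] | intermediate
10 | 2,5-dimethoxyaniline | COc1ccc(OC)c(N)c1 | intermediate
11 | (2E,4R)-2,4-dimethyloct-2-enoyl chloride | CCCC[C@@H](C)/C=C(\C)C(Cl)=O | intermediate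
12 | (2E,4R)-N-(2,5-dimethoxyphenyl)-2,4-dimethyloct-2-enamide | CCCC[C@@H](C)/C=C(\C)C(=O)Nc1cc(OC)ccc1OC | intermediate
13 | (2E,4R)-N-(6,6-dimethoxy-3-oxocyclohexa-1,4-dien-1-yl)-2,4-dimethyloct-2-enamide | CCCC[C@@H](C)/C=C(\C)C(=O)NC1=CC(=O)C=CC1(OC)OC | intermediate
14 | (2E,4R)-N-[(1S,6R)-2,2-dimethoxy-5-oxo-7-oxabicyclo[4.1.0]hept-3-en-3-yl]-2,4-dimethyloct-2-enamide | CCCC[C@@H](C)/C=C(\C)C(=O)NC1=CC(=O)[C@@H]2O[C@@H]2C1(OC)OC | intermediate
15 | (2E,4R)-N-[(1S,5S,6R)-5-hydroxy-2,2-dimethoxy-5-[methoxy(trimethylsilyl)methyl]-7-oxabicyclo[4.1.0]hept-3-en-3-yl]-2,4-dimethyloct-2-enamide (OH cis to the oxirane oxygen; present as its alkoxide; side-chain carbon unassigned) | CCCC[C@@H](C)/C=C(\C)C(=O)NC1=C[C@@](O)(C(OC)[Si](C)(C)C)[C@@H]2O[C@@H]2C1(OC)OC | intermediate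
16 | (2E,4R)-N-[(1S,6S)-2,2-dimethoxy-5-(methoxymethylidene)-7-oxabicyclo[4.1.0]hept-3-en-3-yl]-2,4-dimethyloct-2-enamide (E/Z mixture at the enol ether) | CCCC[C@@H](C)/C=C(\C)C(=O)NC1=CC(=COC)[C@@H]2O[C@@H]2C1(OC)OC | intermediate
17 | (2E,4R)-N-[(1S,5R,6R)-5-hydroxy-5-[hydroxy(methoxy)methyl]-2,2-dimethoxy-7-oxabicyclo[4.1.0]hept-3-en-3-yl]-2,4-dimethyloct-2-enamide (ring OH trans to the oxirane oxygen; hemiacetal carbon unassigned) | CCCC[C@@H](C)/C=C(\C)C(=O)NC1=C[C@](O)(C(O)OC)[C@@H]2O[C@@H]2C1(OC)OC | intermediate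
18 | (2E,4R)-N-[(1S,5R,6R)-5-formyl-5-hydroxy-2,2-dimethoxy-7-oxabicyclo[4.1.0]hept-3-en-3-yl]-2,4-dimethyloct-2-enamide (OH trans to the oxirane oxygen) | CCCC[C@@H](C)/C=C(\C)C(=O)NC1=C[C@](O)(C=O)[C@@H]2O[C@@H]2C1(OC)OC | intermediate
19 | (2E,4R)-N-[(1S,5S,6R)-5-hydroxy-5-[(E)-2-iodoethenyl]-2,2-dimethoxy-7-oxabicyclo[4.1.0]hept-3-en-3-yl]-2,4-dimethyloct-2-enamide | CCCC[C@@H](C)/C=C(\C)C(=O)NC1=C[C@](O)(/C=C/I)[C@@H]2O[C@@H]2C1(OC)OC | intermediate
20 | (2E,4R)-N-[(1S,5S,6R)-5-hydroxy-5-[(E)-2-iodoethenyl]-2-oxo-7-oxabicyclo[4.1.0]hept-3-en-3-yl]-2,4-dimethyloct-2-enamide | CCCC[C@@H](C)/C=C(\C)C(=O)NC1=C[C@](O)(/C=C/I)[C@@H]2O[C@@H]2C1=O | intermediate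
21 | cyclopentane-1,3-dione | O=C1CCC(=O)C1 | starting material
22 | 2-(hydroxyimino)cyclopentane-1,3-dione | O=C1CCC(=O)C1=NO | intermediate
23 | 2-amino-3-hydroxycyclopent-2-en-1-one hydrochloride | Cl.NC1=C(O)CCC1=O | intermediate
24 | prop-2-yn-1-ol | C#CCO | starting material
25 | (E)-3-(tributylstannyl)prop-2-en-1-ol | CCCC[Sn](CCCC)(CCCC)/C=C/CO | intermediate
26 | (E)-3-(tributylstannyl)prop-2-enal | CCCC[Sn](CCCC)(CCCC)/C=C/C=O | intermediate
27 | ethyl (2E,4E)-5-(tributylstannyl)penta-2,4-dienoate | CCCC[Sn](CCCC)(CCCC)/C=C/C=C/C(=O)OCC | intermediate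
28 | (2E,4E)-5-(tributylstannyl)penta-2,4-dienoic acid | CCCC[Sn](CCCC)(CCCC)/C=C/C=C/C(=O)O | intermediate
29 | (2E,4E)-5-(tributylstannyl)penta-2,4-dienoic pivalic anhydride | CCCC[Sn](CCCC)(CCCC)/C=C/C=C/C(=O)OC(=O)C(C)(C)C | intermediate
30 | (2E,4E)-N-(2-hydroxy-5-oxocyclopent-1-en-1-yl)-5-(tributylstannyl)penta-2,4-dienamide | CCCC[Sn](CCCC)(CCCC)/C=C/C=C/C(=O)NC1=C(O)CCC1=O | intermediate
31 | (2E,4R)-N-[(1S,5R,6R)-5-hydroxy-5-[(1E,3E,5E)-7-[(2-hydroxy-5-oxocyclopent-1-en-1-yl)amino]-7-oxohepta-1,3,5-trien-1-yl]-2-oxo-7-oxabicyclo[4.1.0]hept-3-en-3-yl]-2,4-dimethyloct-2-enamide | CCCC[C@@H](C)/C=C(\C)C(=O)NC1=C[C@](O)(/C=C/C=C/C=C/C(=O)NC2=C(O)CCC2=O)[C@@H]2O[C@@H]2C1=O | target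

**Totals**
Total step count: 21.
Longest linear sequence: 11 steps (steps 1–3, 7–13 and 21; the hydroquinone line, steps 4–13 and 21, is equally long).

**Steps most likely to fail, with fallbacks**

Step 10. The bulky silyl carbanion may not add to the carbonyl once the amide N–H is deprotonated, or the adduct may not eliminate cleanly. The fallback sets out from 14: the smaller Me3SiCH2Li (3 equiv, THF, −78 °C) adds to give the β-silyl carbinol F1, and t-BuOK then brings about Peterson elimination to the exocyclic methylene compound F2. OsO4/NMO dihydroxylates F2 on the face opposite the oxirane to give the diol F3, and SO3·pyridine/DMSO/i-Pr2NEt oxidises its primary alcohol, which comes back to the route at 18.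

Step 11. The osmylation may over-oxidise the electron-rich diene-amide, or the hemiacetal may not collapse cleanly under aqueous conditions. The fallback sets out from 16: dimethyldioxirane (acetone, −78 °C, 1 equiv) epoxidises the enol ether from the same open face to give the spiro methoxy-oxirane F4, which is hydrolysed on wet silica at pH 7 with loss of methanol and comes back at 18.

Step 12. The free α-hydroxy aldehyde may bind chromium or undergo α-ketol shift before it is olefinated. The fallback sets out from 18: TESOTf/2,6-lutidine gives the triethylsilyl ether F5, and dimethyl (1-diazo-2-oxopropyl)phosphonate with K2CO3 in MeOH homologates it to the terminal alkyne F6. Bu3SnH with PdCl2(PPh3)2 (cat.) gives the (E)-vinylstannane F7, and I2 (CH2Cl2, 0 °C) converts it to the vinyl iodide silyl ether F8. Aqueous HF in MeCN then removes the silyl ether and the dimethyl ketal together, coming back at 20.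

**Further compounds**
F1 | step 10 | (2E,4R)-N-[(1S,5S,6R)-5-hydroxy-2,2-dimethoxy-5-[(trimethylsilyl)methyl]-7-oxabicyclo[4.1.0]hept-3-en-3-yl]-2,4-dimethyloct-2-enamide | CCCC[C@@H](C)/C=C(\C)C(=O)NC1=C[C@@](O)(C[Si](C)(C)C)[C@@H]2O[C@@H]2C1(OC)OC
F2 | step 10 | (2E,4R)-N-[(1S,6S)-2,2-dimethoxy-5-methylidene-7-oxabicyclo[4.1.0]hept-3-en-3-yl]-2,4-dimethyloct-2-enamide | CCCC[C@@H](C)/C=C(\C)C(=O)NC1=CC(=C)[C@@H]2O[C@@H]2C1(OC)OC
F3 | step 10 | (2E,4R)-N-[(1S,5S,6R)-5-hydroxy-5-(hydroxymethyl)-2,2-dimethoxy-7-oxabicyclo[4.1.0]hept-3-en-3-yl]-2,4-dimethyloct-2-enamide (ring OH trans to the oxirane oxygen) | CCCC[C@@H](C)/C=C(\C)C(=O)NC1=C[C@](O)(CO)[C@@H]2O[C@@H]2C1(OC)OC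
F4 | step 11 | spiro methoxy-oxirane of 16 (new oxirane spanning ring C5 and the former enol-ether carbon, its oxygen on C5 trans to the ring oxirane oxygen) | CCCC[C@@H](C)/C=C(\C)C(=O)NC1=C[C@@]2(OC2OC)[C@@H]3O[C@@H]3C1(OC)OC
F5 | step 12 | (2E,4R)-N-[(1S,5R,6R)-5-formyl-2,2-dimethoxy-5-(triethylsilyloxy)-7-oxabicyclo[4.1.0]hept-3-en-3-yl]-2,4-dimethyloct-2-enamide | CCCC[C@@H](C)/C=C(\C)C(=O)NC1=C[C@](O[Si](CC)(CC)CC)(C=O)[C@@H]2O[C@@H]2C1(OC)OC
F6 | step 12 | (2E,4R)-N-[(1S,5S,6R)-5-ethynyl-2,2-dimethoxy-5-(triethylsilyloxy)-7-oxabicyclo[4.1.0]hept-3-en-3-yl]-2,4-dimethyloct-2-enamide | CCCC[C@@H](C)/C=C(\C)C(=O)NC1=C[C@](O[Si](CC)(CC)CC)(C#C)[C@@H]2O[C@@H]2C1(OC)OC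
F7 | step 12 | (2E,4R)-N-[(1S,5S,6R)-2,2-dimethoxy-5-[(E)-2-(tributylstannyl)ethenyl]-5-(triethylsilyloxy)-7-oxabicyclo[4.1.0]hept-3-en-3-yl]-2,4-dimethyloct-2-enamide | CCCC[C@@H](C)/C=C(\C)C(=O)NC1=C[C@](O[Si](CC)(CC)CC)(/C=C/[Sn](CCCC)(CCCC)CCCC)[C@@H]2O[C@@H]2C1(OC)OC
F8 | step 12 | (2E,4R)-N-[(1S,5S,6R)-5-[(E)-2-iodoethenyl]-2,2-dimethoxy-5-(triethylsilyloxy)-7-oxabicyclo[4.1.0]hept-3-en-3-yl]-2,4-dimethyloct-2-enamide | CCCC[C@@H](C)/C=C(\C)C(=O)NC1=C[C@](O[Si](CC)(CC)CC)(/C=C/I)[C@@H]2O[C@@H]2C1(OC)OC
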